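**Retrosynthetic overview**

The target is a (2S)-flavanone (benzo ring A, pyranone ring C, aryl ring B) joined by an ether oxygen from C3 of ring B to C4 of the para-phenylene ring F of a flavone (benzo ring D, pyranone ring E).
1. Last operations: the four benzyl ethers are removed, and the C4 carbonyl of ring C is made by C4–H oxidation of a flavan, so the base-labile C2 stereocentre travels as a plain ether carbon.
2. Key cut: pyranone ring E, whose atoms O1, C2, C3 and C4 lie between ring D and ring F, is opened at C4a–C4, C4–C3 and O1–C2 into an ortho-iodophenol, carbon monoxide and an aryl alkyne that already holds the finished (S)-flavan.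
3. Flavan ring C: O1–C2 by Mitsunobu closure (inversion) of an (R)-carbinol from asymmetric transfer hydrogenation of a dihydrochalcone, itself from Claisen–Schmidt union of a ring B acetophenone (diaryl ether by Chan–Lam coupling) and a ring A salicylaldehyde.
4. Ring order: diaryl ether link, then ring C, then ring E.

Key step: step 12

Remark: 3,5-bis(benzyloxy)phenol is taken as a purchased compound; it can otherwise be made by partial benzylation of phloroglucinol.

**Route**

Step 1
Reactants: 1 3',4'-dihydroxyacetophenone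
Product: 2 1-[4-(benzyloxy)-3-hydroxyphenyl]ethan-1-one
Conditions: BnBr (1.05 equiv), NaHCO3, NaI (cat.), DMF, 40 °C
Reagents that add atoms: benzyl bromide, BrCc1ccccc1
Why: Williamson etherification; the 4-OH, para to the acetyl group, is the more acidic phenol and the only one ionised by hydrogencarbonate, so one equivalent of benzyl bromide should alkylate it selectively.

Step 2
Reactants: 2 1-[4-(benzyloxy)-3-hydroxyphenyl]ethan-1-one; 3 4-bromophenylboronic acid
Product: 4 1-[4-(benzyloxy)-3-(4-bromophenoxy)phenyl]ethan-1-one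
Conditions: Cu(OAc)2 (0.2 equiv), pyridine, 4 Å MS, CH2Cl2, O2 (1 atm), rt
Reagents that add atoms: none
Why: Chan–Lam oxidative O-arylation of the phenol by the arylboronic acid proceeds at room temperature and leaves the aryl bromide and the ketone untouched, so the bromide is kept as the later alkyne handle.

Step 3
Reactants: 5 2,4,6-trihydroxybenzaldehyde
Product: 6 2,6-dihydroxy-4-methoxybenzaldehyde
Conditions: MeI (1.0 equiv), K2CO3 (1.0 equiv), acetone, 0 °C → rt
Reagents that add atoms: iodomethane, CI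
Why: Williamson etherification; the 4-OH is para to the formyl group and not hydrogen-bonded to it, so it is the most acidic and most nucleophilic hydroxyl and should be methylated first when base and iodomethane are limited to one equivalent.

Step 4
Reactants: 6 2,6-dihydroxy-4-methoxybenzaldehyde
Product: 7 2-(benzyloxy)-6-hydroxy-4-methoxybenzaldehyde
Conditions: BnBr (1.05 equiv), K2CO3 (1.1 equiv), DMF, rt
Reagents that add atoms: benzyl bromide, BrCc1ccccc1
Why: Williamson mono-benzylation; the two hydroxyls are equivalent so only one mono-ether can form, and the remaining hydroxyl is chelated to the formyl group and should react much more slowly.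

Step 5
Reactants: 4 1-[4-(benzyloxy)-3-(4-bromophenoxy)phenyl]ethan-1-one; 7 2-(benzyloxy)-6-hydroxy-4-methoxybenzaldehyde
Product: 8 (E)-1-[4-(benzyloxy)-3-(4-bromophenoxy)phenyl]-3-[2-(benzyloxy)-6-hydroxy-4-methoxyphenyl]prop-2-en-1-one
Conditions: KOH (50 % aq., excess), EtOH–THF, rt → 40 °C; AcOH to pH 6–7
Reagents that add atoms: none
Why: Claisen–Schmidt condensation; the enolate of ketone 4 adds to aldehyde 7 and E1cB dehydration should give the E-enone, which stays open as its phenoxide in base, while the near-neutral quench avoids acid-induced closure to a flavylium salt.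

Step 6
Reactants: 8 (E)-1-[4-(benzyloxy)-3-(4-bromophenoxy)phenyl]-3-[2-(benzyloxy)-6-hydroxy-4-methoxyphenyl]prop-2-en-1-one
Product: 9 1-[4-(benzyloxy)-3-(4-bromophenoxy)phenyl]-3-[2-(benzyloxy)-6-hydroxy-4-methoxyphenyl]propan-1-one
Conditions: H2 (3 atm), RhCl(PPh3)3 (5 mol %), THF–EtOH, 40 °C
Reagents that add atoms: none
Why: Homogeneous hydrogenation with RhCl(PPh3)3 should saturate the disubstituted enone C=C while sparing the aryl bromide, the benzyl ethers and the ketone, all of which a heterogeneous palladium catalyst would attack.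

Step 7
Reactants: 9 1-[4-(benzyloxy)-3-(4-bromophenoxy)phenyl]-3-[2-(benzyloxy)-6-hydroxy-4-methoxyphenyl]propan-1-one
Product: 10 (1R)-1-[4-(benzyloxy)-3-(4-bromophenoxy)phenyl]-3-[2-(benzyloxy)-6-hydroxy-4-methoxyphenyl]propan-1-ol
Conditions: RuCl(p-cymene)[(R,R)-TsDPEN] (2 mol %), HCO2H–Et3N (5:2), DMF, 40 °C
Reagents that add atoms: none
Why: Noyori asymmetric transfer hydrogenation of an aryl alkyl ketone; the (R,R) catalyst delivers hydride through the six-membered Ru–H/N–H transition state with the aryl group against the cymene ligand, in the same facial sense that turns acetophenone into (R)-1-phenylethanol, so the (R)-carbinol should result.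

Step 8
Reactants: 10 (1R)-1-[4-(benzyloxy)-3-(4-bromophenoxy)phenyl]-3-[2-(benzyloxy)-6-hydroxy-4-methoxyphenyl]propan-1-ol
Product: 11 (2S)-5-(benzyloxy)-2-[4-(benzyloxy)-3-(4-bromophenoxy)phenyl]-7-methoxychromane
Conditions: PPh3, DIAD, toluene, −20 → 0 °C
Reagents that add atoms: none
Why: Intramolecular Mitsunobu etherification; the phenol displaces the alkoxyphosphonium group in a 6-exo-tet SN2 closure of ring C with inversion, turning the (R)-carbinol into the (2S)-flavan, and the cold, non-polar medium is chosen to suppress ionisation of the benzylic centre.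

Step 9
Reactants: 11 (2S)-5-(benzyloxy)-2-[4-(benzyloxy)-3-(4-bromophenoxy)phenyl]-7-methoxychromane; 12 ethynyltrimethylsilane
Product: 13 (2S)-5-(benzyloxy)-2-{4-(benzyloxy)-3-[4-(trimethylsilylethynyl)phenoxy]phenyl}-7-methoxychromane
Conditions: PdCl2(PhCN)2 (3 mol %), [HP(t-Bu)3]BF4 (6 mol %), CuI (2 mol %), i-Pr2NH, dioxane, rt → 45 °C
Reagents that add atoms: none
Why: Sonogashira coupling; the bulky electron-rich phosphine lets the electron-rich aryl bromide undergo oxidative addition at mild temperature, and the flavan stereocentre is not involved.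

Step 10
Reactants: 13 (2S)-5-(benzyloxy)-2-{4-(benzyloxy)-3-[4-(trimethylsilylethynyl)phenoxy]phenyl}-7-methoxychromane
Product: 14 (2S)-5-(benzyloxy)-2-[4-(benzyloxy)-3-(4-ethynylphenoxy)phenyl]-7-methoxychromane
Conditions: K2CO3 (0.2 equiv), MeOH–THF, rt
Reagents that add atoms: none
Why: Base-catalysed methanolysis of the alkynyl C–Si bond (protodesilylation) frees the terminal alkyne under conditions to which ethers and the flavan are inert.

Step 11
Reactants: 15 3,5-bis(benzyloxy)phenol
Product: 16 3,5-bis(benzyloxy)-2-iodophenol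
Conditions: NIS (1.0 equiv), CH2Cl2, −20 → 0 °C, dark
Reagents that add atoms: N-iodosuccinimide, O=C1CCC(=O)N1I
Why: Electrophilic aromatic iodination; the two equivalent positions ortho to the free hydroxyl are favoured over C4, which is flanked by two benzyloxy groups, so the 2-iodo isomer should be the main product and the minor 4-iodo isomer is removed by chromatography.

Step 12
Reactants: 14 (2S)-5-(benzyloxy)-2-[4-(benzyloxy)-3-(4-ethynylphenoxy)phenyl]-7-methoxychromane; 16 3,5-bis(benzyloxy)-2-iodophenol; 17 carbon monoxide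
Product: 20 5,7-bis(benzyloxy)-2-{4-[2-(benzyloxy)-5-[(2S)-5-(benzyloxy)-7-methoxychroman-2-yl]phenoxy]phenyl}-4H-chromen-4-one, via hydroxyaryl ynone 18 (not isolated), via diethylamino enone 19 (not isolated)
Conditions: PdCl2(PPh3)2 (5 mol %), CO (20 atm), Et2NH (solvent), 120 °C, autoclave
Reagents that add atoms: none
Why: Oxidative addition of the C–I bond of 16 to zerovalent palladium (formed in the flask from PdCl2(PPh3)2), migratory insertion of CO to the aroylpalladium species, amine-assisted transfer of the acetylide of 14 and reductive elimination should give ynone 18, which holds the new C4a–C4 and C4–C3 bonds of ring E. Diethylamine then adds to the ynone to give β-amino enone 19, and the ortho hydroxyl attacks the β-carbon and expels the amine, forming O1–C2. The closest known reaction type is the palladium-catalysed carbonylative annulation of ortho-iodophenols with terminal aryl acetylenes in secondary amines (carbonylative Sonogashira coupling followed by cyclisation), which gives flavones. Ring E closes in the 6-endo mode (6-endo-trig addition–elimination on the enaminone, formally 6-endo-dig on the ynone); no stereocentre is formed, and C2 of ring C is an ether carbon with no neighbouring carbonyl, so the amine cannot epimerise it. The step needs carbonylative over direct coupling, which CO pressure and the ready migration of the electron-rich aryl group to CO should secure, and 6-endo over 5-exo closure (aurone), which the amine-derived enaminone secures because its β-carbon is the site the phenol attacks by addition–elimination.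

Step 13
Reactants: 20 5,7-bis(benzyloxy)-2-{4-[2-(benzyloxy)-5-[(2S)-5-(benzyloxy)-7-methoxychroman-2-yl]phenoxy]phenyl}-4H-chromen-4-one
Product: 21 5,7-bis(benzyloxy)-2-{4-[2-(benzyloxy)-5-[(2S)-5-(benzyloxy)-4-hydroxy-7-methoxychroman-2-yl]phenoxy]phenyl}-4H-chromen-4-one (C4 epimers)
Conditions: DDQ (1.2 equiv), 1,4-dioxane–pH 7 phosphate buffer (10:1), 0 °C → rt
Reagents that add atoms: water, O
Why: Benzylic oxidation by hydride abstraction, the known C4 oxygenation of flavans with DDQ; C4 is benzylic to the trioxygenated ring A, whose 5-, 7- and O1 oxygens stabilise the cation that water then captures, C2 is not touched so its S configuration should be retained, and any flavanone formed by further oxidation converges in step 14.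

Step 14
Reactants: 21 5,7-bis(benzyloxy)-2-{4-[2-(benzyloxy)-5-[(2S)-5-(benzyloxy)-4-hydroxy-7-methoxychroman-2-yl]phenoxy]phenyl}-4H-chromen-4-one (C4 epimers)
Product: 22 5,7-bis(benzyloxy)-2-{4-[2-(benzyloxy)-5-[(2S)-5-(benzyloxy)-7-methoxy-4-oxochroman-2-yl]phenoxy]phenyl}-4H-chromen-4-one
Conditions: Dess–Martin periodinane (1.5 equiv), pyridine, CH2Cl2, 0 °C → rt
Reagents that add atoms: none
Why: Dess–Martin oxidation of the secondary benzylic alcohol merges both C4 epimers into the flavanone under buffered, non-basic conditions, so the retro-oxa-Michael ring opening that would racemise C2 is not triggered.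

Step 15
Reactants: 22 5,7-bis(benzyloxy)-2-{4-[2-(benzyloxy)-5-[(2S)-5-(benzyloxy)-7-methoxy-4-oxochroman-2-yl]phenoxy]phenyl}-4H-chromen-4-one
Product: 23 5,7-dihydroxy-2-{4-[2-hydroxy-5-[(2S)-5-hydroxy-7-methoxy-4-oxochroman-2-yl]phenoxy]phenyl}-4H-chromen-4-one
Conditions: H2 (1 atm), Pd/C (10 wt %), EtOAc–MeOH (1:1), rt, stopped at full debenzylation
Reagents that add atoms: none
Why: Catalytic hydrogenolysis should cleave the four aryl benzyl ethers in neutral medium, where the flavone C2=C3 bond and the flavanone carbonyl react much more slowly and the 5-hydroxyflavanone is not exposed to base, so the 2S centre should survive.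

**Compound list**

1 | 3',4'-dihydroxyacetophenone | CC(=O)c1ccc(O)c(O)c1 | starting material
2 | 1-[4-(benzyloxy)-3-hydroxyphenyl]ethan-1-one | CC(=O)c1ccc(OCc2ccccc2)c(O)c1 | intermediate
3 | 4-bromophenylboronic acid | OB(O)c1ccc(Br)cc1 | starting material
4 | 1-[4-(benzyloxy)-3-(4-bromophenoxy)phenyl]ethan-1-one | CC(=O)c1ccc(OCc2ccccc2)c(Oc2ccc(Br)cc2)c1 | intermediate
5 | 2,4,6-trihydroxybenzaldehyde | O=Cc1c(O)cc(O)cc1O | starting material
6 | 2,6-dihydroxy-4-methoxybenzaldehyde | COc1cc(O)c(C=O)c(O)c1 | intermediate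
7 | 2-(benzyloxy)-6-hydroxy-4-methoxybenzaldehyde | COc1cc(O)c(C=O)c(OCc2ccccc2)c1 | intermediate
8 | (E)-1-[4-(benzyloxy)-3-(4-bromophenoxy)phenyl]-3-[2-(benzyloxy)-6-hydroxy-4-methoxyphenyl]prop-2-en-1-one | COc1cc(O)c(/C=C/C(=O)c2ccc(OCc3ccccc3)c(Oc3ccc(Br)cc3)c2)c(OCc2ccccc2)c1 | intermediate
9 | 1-[4-(benzyloxy)-3-(4-bromophenoxy)phenyl]-3-[2-(benzyloxy)-6-hydroxy-4-methoxyphenyl]propan-1-one | COc1cc(O)c(CCC(=O)c2ccc(OCc3ccccc3)c(Oc3ccc(Br)cc3)c2)c(OCc2ccccc2)c1 | intermediate
10 | (1R)-1-[4-(benzyloxy)-3-(4-bromophenoxy)phenyl]-3-[2-(benzyloxy)-6-hydroxy-4-methoxyphenyl]propan-1-ol | COc1cc(O)c(CC[C@@H](O)c2ccc(OCc3ccccc3)c(Oc3ccc(Br)cc3)c2)c(OCc2ccccc2)c1 | intermediate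
11 | (2S)-5-(benzyloxy)-2-[4-(benzyloxy)-3-(4-bromophenoxy)phenyl]-7-methoxychromane | COc1cc(OCc2ccccc2)c2c(c1)O[C@H](c1ccc(OCc3ccccc3)c(Oc3ccc(Br)cc3)c1)CC2 | intermediate
12 | ethynyltrimethylsilane | C#C[Si](C)(C)C | starting material
13 | (2S)-5-(benzyloxy)-2-{4-(benzyloxy)-3-[4-(trimethylsilylethynyl)phenoxy]phenyl}-7-methoxychromane | COc1cc(OCc2ccccc2)c2c(c1)O[C@H](c1ccc(OCc3ccccc3)c(Oc3ccc(C#C[Si](C)(C)C)cc3)c1)CC2 | intermediate
14 | (2S)-5-(benzyloxy)-2-[4-(benzyloxy)-3-(4-ethynylphenoxy)phenyl]-7-methoxychromane | COc1cc(OCc2ccccc2)c2c(c1)O[C@H](c1ccc(OCc3ccccc3)c(Oc3ccc(C#C)cc3)c1)CC2 | intermediate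
15 | 3,5-bis(benzyloxy)phenol | Oc1cc(OCc2ccccc2)cc(OCc2ccccc2)c1 | starting material
16 | 3,5-bis(benzyloxy)-2-iodophenol | Oc1cc(OCc2ccccc2)cc(OCc2ccccc2)c1I | intermediate
17 | carbon monoxide | [C-]#[O+] | starting material
18 | 1-[2,4-bis(benzyloxy)-6-hydroxyphenyl]-3-{4-[2-(benzyloxy)-5-[(2S)-5-(benzyloxy)-7-methoxychroman-2-yl]phenoxy]phenyl}prop-2-yn-1-one | COc1cc(OCc2ccccc2)c2c(c1)O[C@H](c1ccc(OCc3ccccc3)c(Oc3ccc(C#CC(=O)c4c(O)cc(OCc5ccccc5)cc4OCc4ccccc4)cc3)c1)CC2 | intermediate
19 | 1-[2,4-bis(benzyloxy)-6-hydroxyphenyl]-3-(diethylamino)-3-{4-[2-(benzyloxy)-5-[(2S)-5-(benzyloxy)-7-methoxychroman-2-yl]phenoxy]phenyl}prop-2-en-1-one | COc1cc(OCc2ccccc2)c2c(c1)O[C@H](c1ccc(OCc3ccccc3)c(Oc3ccc(C(=CC(=O)c4c(O)cc(OCc5ccccc5)cc4OCc4ccccc4)N(CC)CC)cc3)c1)CC2 | intermediate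
20 | 5,7-bis(benzyloxy)-2-{4-[2-(benzyloxy)-5-[(2S)-5-(benzyloxy)-7-methoxychroman-2-yl]phenoxy]phenyl}-4H-chromen-4-one | COc1cc(OCc2ccccc2)c2c(c1)O[C@H](c1ccc(OCc3ccccc3)c(Oc3ccc(-c4cc(=O)c5c(OCc6ccccc6)cc(OCc6ccccc6)cc5o4)cc3)c1)CC2 | intermediate
21 | 5,7-bis(benzyloxy)-2-{4-[2-(benzyloxy)-5-[(2S)-5-(benzyloxy)-4-hydroxy-7-methoxychroman-2-yl]phenoxy]phenyl}-4H-chromen-4-one (C4 epimers) | COc1cc(OCc2ccccc2)c2c(c1)O[C@H](c1ccc(OCc3ccccc3)c(Oc3ccc(-c4cc(=O)c5c(OCc6ccccc6)cc(OCc6ccccc6)cc5o4)cc3)c1)CC2O | intermediate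
22 | 5,7-bis(benzyloxy)-2-{4-[2-(benzyloxy)-5-[(2S)-5-(benzyloxy)-7-methoxy-4-oxochroman-2-yl]phenoxy]phenyl}-4H-chromen-4-one | COc1cc(OCc2ccccc2)c2c(c1)O[C@H](c1ccc(OCc3ccccc3)c(Oc3ccc(-c4cc(=O)c5c(OCc6ccccc6)cc(OCc6ccccc6)cc5o4)cc3)c1)CC2=O | intermediate
23 | 5,7-dihydroxy-2-{4-[2-hydroxy-5-[(2S)-5-hydroxy-7-methoxy-4-oxochroman-2-yl]phenoxy]phenyl}-4H-chromen-4-one | COc1cc(O)c2c(c1)O[C@H](c1ccc(O)c(Oc3ccc(-c4cc(=O)c5c(O)cc(O)cc5o4)cc3)c1)CC2=O | target

**Step count**

Total steps: 15. Longest linear sequence: 12 steps (steps 1, 2, 5–10 and 12–15 from compound 1; equally steps 3–10 and 12–15 from compound 5).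

**Steps most likely to fail**

1. Step 12 (key step). The aroylpalladium intermediate may be diverted by diethylamine (aminocarbonylation to the diethylamide). Coupling may also occur before CO insertion and be followed by closure to a 2-arylbenzofuran, or the hindered, electron-rich iodide may be protodeiodinated at 120 °C. The fallback builds the ynone without palladium or carbon monoxide; it sets out from compound 5 and alkyne 14 and comes back to the route at ynone 18. Compound 5 is benzylated twice (BnBr, K2CO3, DMF; the last hydroxyl is chelated and stays free) to give 2,4-bis(benzyloxy)-6-hydroxybenzaldehyde F1. Its hydroxyl is capped (MOMCl, i-Pr2NEt, CH2Cl2) to give 2,4-bis(benzyloxy)-6-(methoxymethoxy)benzaldehyde F2. The lithium acetylide of 14 (n-BuLi, THF, −78 °C) is added to F2 to give the propargylic alcohol 1-[2,4-bis(benzyloxy)-6-(methoxymethoxy)phenyl]-3-{4-[2-(benzyloxy)-5-[(2S)-5-(benzyloxy)-7-methoxychroman-2-yl]phenoxy]phenyl}prop-2-yn-1-ol F3 as a mixture of carbinol epimers. Oxidation with MnO2 in CH2Cl2 gives the protected ynone 1-[2,4-bis(benzyloxy)-6-(methoxymethoxy)phenyl]-3-{4-[2-(benzyloxy)-5-[(2S)-5-(benzyloxy)-7-methoxychroman-2-yl]phenoxy]phenyl}prop-2-yn-1-one F4. Dilute HCl in MeOH–THF at room temperature removes the acetal to give 18, which on warming in Et2NH–EtOH should close through enaminone 19 to 20.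

2. Step 13. Control over oxidation level and site may be lost. The labile 4-ol may ionise again, lose H3 and suffer a second hydride abstraction, which would aromatise ring C to a flavylium ion and erase C2. The C4 cation may also alkylate ring A of a second molecule, or hydride may be taken from C2 instead of C4. The fallback moves the C4 oxygenation ahead of the union, so that it is run and checked (site, enantiopurity) on a small intermediate and the oxygen is carried through the key step as a silyl ether; it sets out from 14 and comes back at 21. Alkyne 14 is oxidised (DDQ, dioxane–pH 7 buffer) to (2S)-5-(benzyloxy)-2-[4-(benzyloxy)-3-(4-ethynylphenoxy)phenyl]-7-methoxychroman-4-ol F5. This is silylated at once (TBSCl, imidazole, DMF) to (2S)-5-(benzyloxy)-2-[4-(benzyloxy)-3-(4-ethynylphenoxy)phenyl]-4-(tert-butyldimethylsilyloxy)-7-methoxychromane F6. The carbonylative annulation of F6 with 16 and 17 under the conditions of step 12 gives 5,7-bis(benzyloxy)-2-{4-[2-(benzyloxy)-5-[(2S)-5-(benzyloxy)-4-(tert-butyldimethylsilyloxy)-7-methoxychroman-2-yl]phenoxy]phenyl}-4H-chromen-4-one F7. TBAF buffered with AcOH in THF then frees 21.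

3. Step 8. The oxyphosphonium intermediate may ionise at the benzylic carbon, which the para-benzyloxy group stabilises as a cation; this SN1 leakage would lower the enantiopurity, and elimination to the styrene may compete. The fallback sets C2 by hydrogenation instead of substitution; it sets out from ketone 9 and comes back at 11. Ketone 9 is cyclodehydrated through its cyclic hemiketal (TsOH cat., toluene, 4 Å MS, 70 °C) to 5-(benzyloxy)-2-[4-(benzyloxy)-3-(4-bromophenoxy)phenyl]-7-methoxy-4H-chromene F8. Asymmetric hydrogenation of the enol ether C2=C3 bond (H2 50 bar, [Ir(cod)(tBu-PHOX)]BArF, CH2Cl2, rt; ligand enantiomer chosen to give 2S), a known route to 2-arylchromanes that leaves aryl bromides and benzyl ethers intact, should give 11.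

**Further compounds**

F1 | step 12 | 2,4-bis(benzyloxy)-6-hydroxybenzaldehyde | O=Cc1c(O)cc(OCc2ccccc2)cc1OCc1ccccc1
F2 | step 12 | 2,4-bis(benzyloxy)-6-(methoxymethoxy)benzaldehyde | COCOc1cc(OCc2ccccc2)cc(OCc2ccccc2)c1C=O
F3 | step 12 | 1-[2,4-bis(benzyloxy)-6-(methoxymethoxy)phenyl]-3-{4-[2-(benzyloxy)-5-[(2S)-5-(benzyloxy)-7-methoxychroman-2-yl]phenoxy]phenyl}prop-2-yn-1-ol (carbinol epimers) | COc1cc(OCc2ccccc2)c2c(c1)O[C@H](c1ccc(OCc3ccccc3)c(Oc3ccc(C#CC(O)c4c(OCOC)cc(OCc5ccccc5)cc4OCc4ccccc4)cc3)c1)CC2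
F4 | step 12 | 1-[2,4-bis(benzyloxy)-6-(methoxymethoxy)phenyl]-3-{4-[2-(benzyloxy)-5-[(2S)-5-(benzyloxy)-7-methoxychroman-2-yl]phenoxy]phenyl}prop-2-yn-1-one | COc1cc(OCc2ccccc2)c2c(c1)O[C@H](c1ccc(OCc3ccccc3)c(Oc3ccc(C#CC(=O)c4c(OCOC)cc(OCc5ccccc5)cc4OCc4ccccc4)cc3)c1)CC2
F5 | step 13 | (2S)-5-(benzyloxy)-2-[4-(benzyloxy)-3-(4-ethynylphenoxy)phenyl]-7-methoxychroman-4-ol (C4 epimers) | COc1cc(OCc2ccccc2)c2c(c1)O[C@H](c1ccc(OCc3ccccc3)c(Oc3ccc(C#C)cc3)c1)CC2O
F6 | step 13 | (2S)-5-(benzyloxy)-2-[4-(benzyloxy)-3-(4-ethynylphenoxy)phenyl]-4-(tert-butyldimethylsilyloxy)-7-methoxychromane (C4 epimers) | COc1cc(OCc2ccccc2)c2c(c1)O[C@H](c1ccc(OCc3ccccc3)c(Oc3ccc(C#C)cc3)c1)CC2O[Si](C)(C)C(C)(C)C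
F7 | step 13 | 5,7-bis(benzyloxy)-2-{4-[2-(benzyloxy)-5-[(2S)-5-(benzyloxy)-4-(tert-butyldimethylsilyloxy)-7-methoxychroman-2-yl]phenoxy]phenyl}-4H-chromen-4-one (C4 epimers) | COc1cc(OCc2ccccc2)c2c(c1)O[C@H](c1ccc(OCc3ccccc3)c(Oc3ccc(-c4cc(=O)c5c(OCc6ccccc6)cc(OCc6ccccc6)cc5o4)cc3)c1)CC2O[Si](C)(C)C(C)(C)C
F8 | step 8 | 5-(benzyloxy)-2-[4-(benzyloxy)-3-(4-bromophenoxy)phenyl]-7-methoxy-4H-chromene | COc1cc(OCc2ccccc2)c2c(c1)OC(c1ccc(OCc3ccccc3)c(Oc3ccc(Br)cc3)c1)=CC2
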